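**Plan**

- Retrosynthetic cuts, in order: the ester on O6; then C11=C13 together with O6–H, by tying C13 to O6 as a temporary oxolane; then C4=C5 of the ten-membered ring; then, in one event, the lactone bonds O–C8 and C11–C7; last the tether bond O6–C13, the C7=C8 alkene and C3–C4.
- Forward order: acyclic C1–C3/C8–C10 bromide plus a C5–C7 piece, then a malonate tether on O6. A radical annulation builds oxolane and γ-lactone together as a cis-fused 3,7-dioxabicyclo[3.3.0]octan-2-one (furo[3,4-c]furanone). This bicycle is the template for closing the ten-membered ring at C4=C5; the oxolane is then opened again and O6 is acylated.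
- Enabling feature: O6 (on C6) and C13 (on C11) flank the C7–C11 bond, so the α-methylene-γ-lactone with its neighbouring 6-oxygen is the ring-opened form of that furo[3,4-c]furanone. With C13 joined to O6, lactone annulation across C7=C8 becomes a 5-exo radical closure followed by lactonisation.
- Stereochemistry: C6 is bought as (2S)-but-3-ene-1,2-diol, whose C1–C3 become C5–C7. C7 and C8 are relayed from C6 in the key step. E-C1=C10 comes from syn-carboalumination, ring-cis C4=C5 from the olefination ring closure, and the E side-chain alkene from a stabilised Wittig reaction.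

Key step: step 7

Remark: C-numbers are those of the germacrane skeleton (C1–C10 ring, C11–C13 acrylate unit of the lactone, C14 on C10, C15 on C4; the target is 6R,7R,8S in this numbering). The E/Z ratio of the C7=C8 alkene from step 4 is without consequence, because C8 becomes a planar radical in step 7. The bicyclic core is numbered as tetrahydro-1H,3H-furo[3,4-c]furan-1-one (C1 = C12, C3 = C8, C3a = C7, C4 = C6, O5 = O6, C6 = C13, C6a = C11).

**Route**

Step 1
Reactants: 1 pent-1-en-4-yne; 2 oxirane
Product: 5 (3E)-4-methylhepta-3,6-dien-1-ol, via alkenylalane 3 (not isolated), via lithium alkenylaluminate 4 (not isolated)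
Conditions: AlMe3, Cp2ZrCl2 (25 mol %), ClCH2CH2Cl, 0 → 23 °C; volatiles removed; n-BuLi, THF/hexane, −78 °C; oxirane, −78 → 0 °C; aq. HCl
Reagents that add atoms: trimethylaluminium, C[Al](C)C
Why: Zirconium-catalysed Negishi carboalumination adds methyl and aluminium syn across the terminal alkyne (methyl to the internal carbon, the alkene is left alone), and the derived alkenylaluminate opens oxirane with retention, so the C1=C10 alkene should be fixed as E.

Step 2
Reactants: 5 (3E)-4-methylhepta-3,6-dien-1-ol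
Product: 6 (4E)-7-bromo-4-methylhepta-1,4-diene
Conditions: CBr4, PPh3, CH2Cl2, 0 °C
Reagents that add atoms: tetrabromomethane, BrC(Br)(Br)Br
Why: Appel reaction of a primary alcohol, an SN2 displacement of the alkoxyphosphonium ion that does not touch either alkene.

Step 3
Reactants: 7 (2S)-but-3-ene-1,2-diol
Product: 8 (2S)-1-[(tert-butyldiphenylsilyl)oxy]but-3-en-2-ol
Conditions: TBDPSCl, imidazole, CH2Cl2, −20 → 0 °C
Reagents that add atoms: tert-butyl(chloro)diphenylsilane, CC(C)(C)[Si](Cl)(c1ccccc1)c1ccccc1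
Why: Silylation with a bulky chlorosilane should be selective for the primary hydroxyl; the carbinol that becomes C6 is not touched.

Step 4
Reactants: 8 (2S)-1-[(tert-butyldiphenylsilyl)oxy]but-3-en-2-ol; 6 (4E)-7-bromo-4-methylhepta-1,4-diene (3 equiv)
Product: 9 (2S,3E,6E)-9-bromo-1-[(tert-butyldiphenylsilyl)oxy]-6-methylnona-3,6-dien-2-ol
Conditions: [1,3-bis(2,4,6-trimethylphenyl)imidazolidin-2-ylidene]dichloro(2-isopropoxybenzylidene)ruthenium (second-generation Hoveyda–Grubbs catalyst, 5 mol %), 1,4-benzoquinone (10 mol %), CH2Cl2, 40 °C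
Reagents that add atoms: none
Why: Olefin cross-metathesis between a slowly dimerising secondary allylic alcohol and an excess of a terminal alkene should give mainly the E-alkene, the trisubstituted alkene being inert and benzoquinone suppressing hydride-induced isomerisation.

Step 5
Reactants: 10 di-tert-butyl malonate; 11 paraformaldehyde
Product: 12 di-tert-butyl 2-methylidenepropanedioate
Conditions: Cu(OAc)2 (5 mol %), KOAc, AcOH, 95 °C; distillation
Reagents that add atoms: none
Why: Knoevenagel-type methylenation of a malonate with formaldehyde; the bulky ester groups make this acceptor stable enough to distil and store.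

Step 6
Reactants: 9 (2S,3E,6E)-9-bromo-1-[(tert-butyldiphenylsilyl)oxy]-6-methylnona-3,6-dien-2-ol; 12 di-tert-butyl 2-methylidenepropanedioate
Product: 14 di-tert-butyl 2-[({(2S,3E,6E)-9-bromo-1-[(tert-butyldiphenylsilyl)oxy]-6-methylnona-3,6-dien-2-yl}oxy)methyl]propanedioate, via sodium alkoxide 13 (not isolated)
Conditions: NaH (1.05 equiv), THF, 0 °C; 12 (1.1 equiv), −78 → −40 °C; AcOH, −78 °C
Reagents that add atoms: none
Why: Oxa-Michael addition of the alkoxide to a doubly activated alkene gives a stabilised malonate enolate, so the addition should not revert, and it installs the O6–C13 tether without touching C6.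

Step 7
Reactants: 14 di-tert-butyl 2-[({(2S,3E,6E)-9-bromo-1-[(tert-butyldiphenylsilyl)oxy]-6-methylnona-3,6-dien-2-yl}oxy)methyl]propanedioate
Product: 17 tert-butyl 3-[(2E)-5-bromo-2-methylpent-2-en-1-yl]-4-{[(tert-butyldiphenylsilyl)oxy]methyl}-1-oxotetrahydro-1H,3H-furo[3,4-c]furan-6a-carboxylate (cis-fused; H-3/H-3a trans; H-3a/H-4 trans), via malonyl radical 15 (not isolated), via cyclised C8 radical 16 (not isolated)
Conditions: Mn(OAc)3·2H2O (2.2 equiv), Cu(OAc)2·H2O (1.0 equiv), degassed AcOH (0.02 M), 70 °C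
Reagents that add atoms: none
Why: Manganese triacetate enolises the malonate and oxidises it to the electrophilic malonyl radical 15, which adds 5-exo-trig to C7 and gives the secondary C8 radical 16; the O6–C13 tether makes C11-to-C7 the only five-membered closure, attack on C8 being 6-endo and attack on the remote C1=C10 alkene an eight-membered closure. Copper diacetate oxidises 16 to an alkylcopper, cation-like centre that is captured in a 5-exo sense by the carbonyl oxygen of the ester lying cis on C11, with loss of 2-methylpropene, so C11–C7 and O–C8 should form in one flask. The closest known reaction type is the manganese triacetate/copper diacetate oxidative free-radical cyclisation of unsaturated malonates that ends in lactonisation, here run through an ether tether. C7 is set by C6, because the chair-like transition state of the 3-oxahex-5-enyl radical holds the CH2OTBDPS group pseudo-equatorial and so gives the 6,7-trans oxolane; C11 needs no control since its two esters are identical and only a cis ring fusion can form. C8 is set when the lactone closes on the cis-fused bicycle with the C9 chain on the convex face, which is the 7,8-trans relationship of the target. The step needs lactonisation to outrun copper-mediated β-hydride loss to a C8=C9 diene; the 1,4-disposition of C8 and the ester carbonyl and the easy loss of the tert-butyl group should secure this.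

Step 8
Reactants: 17 tert-butyl ester from step 7
Product: 20 3-[(2E)-5-bromo-2-methylpent-2-en-1-yl]-4-{[(tert-butyldiphenylsilyl)oxy]methyl}tetrahydro-1H,3H-furo[3,4-c]furan-1-one (cis-fused; 3,3a-trans; 3a,4-trans), via trimethylsilyl ester 18 (not isolated), via carboxylic acid 19 (not isolated)
Conditions: Me3SiOTf, 2,6-lutidine, CH2Cl2, 0 °C; aq. NaH2PO4; toluene, 100 °C
Reagents that add atoms: none
Why: Silyl-triflate cleavage of the tert-butyl ester followed by thermal decarboxylation of the malonic-type acid through its enol; reprotonation at C11 can only give the cis-fused bicycle.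

Step 9
Reactants: 20 bromo lactone from step 8; 21 triethyl phosphonoacetate
Product: 23 ethyl (5E)-7-[4-{[(tert-butyldiphenylsilyl)oxy]methyl}-1-oxotetrahydro-1H,3H-furo[3,4-c]furan-3-yl]-2-(diethoxyphosphoryl)-6-methylhept-5-enoate (core as in 20; both C-2 epimers), via sodium phosphonoacetate 22 (not isolated)
Conditions: NaH, 21 (3 equiv), DMF, 0 °C; 20, 45 °C
Reagents that add atoms: none
Why: SN2 C-alkylation of a phosphonate-stabilised carbanion by the primary bromide; this soft anion is far too weak a base to enolise the lactone, and the new C4 centre is lost again in step 12.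

Step 10
Reactants: 23 silyl ether phosphonate
Product: 24 ethyl (5E)-2-(diethoxyphosphoryl)-7-[4-(hydroxymethyl)-1-oxotetrahydro-1H,3H-furo[3,4-c]furan-3-yl]-6-methylhept-5-enoate
Conditions: Bu4NF, AcOH, THF, 23 °C
Reagents that add atoms: none
Why: Fluoride desilylation, buffered with acetic acid so that neither the phosphonoacetate nor the lactone is deprotonated.

Step 11
Reactants: 24 primary alcohol
Product: 25 ethyl (5E)-2-(diethoxyphosphoryl)-7-(4-formyl-1-oxotetrahydro-1H,3H-furo[3,4-c]furan-3-yl)-6-methylhept-5-enoate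
Conditions: Dess–Martin periodinane, CH2Cl2, 23 °C
Reagents that add atoms: none
Why: Dess–Martin oxidation gives the C5 aldehyde under near-neutral conditions that should not epimerise the α-alkoxy centre C6.

Step 12
Reactants: 25 aldehyde phosphonate
Product: 26 tricyclic ethyl ester in which C4=C5 closes the ten-membered ring C1–C10 on the furo[3,4-c]furanone core (C3 cis to C6 across C4=C5; E-C1=C10; C15 = CO2Et)
Conditions: LiCl, i-Pr2NEt, MeCN, 45 °C, 25 added by syringe pump (1 mM)
Reagents that add atoms: none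
Why: Intramolecular Horner–Wadsworth–Emmons olefination under Masamune–Roush conditions; the cis-fused bicycle holds the C5 aldehyde and the C9 chain on the same convex face, and the ester-trans-to-C6 geometry that this olefination favours is the ring-cis alkene the ten-membered ring needs.

Step 13
Reactants: 26 tricyclic ethyl ester
Product: 27 lactol diol (C15 = CH2OH; C12 = CH(OH), both lactol epimers)
Conditions: i-Bu2AlH (4 equiv), CH2Cl2, −78 °C; aq. potassium sodium tartrate
Reagents that add atoms: none
Why: Hydride reduction takes the conjugated ester to the allylic alcohol and stops the lactone at the aluminium hemiacetal at −78 °C; the lactone cannot be spared, so it is restored in step 15.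

Step 14
Reactants: 27 lactol diol
Product: 28 15-O-tert-butyldimethylsilyl lactol
Conditions: TBSCl (1.1 equiv), imidazole, CH2Cl2, −20 °C
Reagents that add atoms: tert-butyl(chloro)dimethylsilane, CC(C)(C)[Si](C)(C)Cl
Why: Silylation should occur at the unhindered primary allylic hydroxyl and leave the hindered lactol hydroxyl.

Step 15
Reactants: 28 silylated lactol
Product: 29 tricyclic lactone with C15 = CH2OTBS (13,6-ether still in place)
Conditions: n-Pr4N[RuO4] (5 mol %), N-methylmorpholine N-oxide, 4 Å sieves, CH2Cl2, 23 °C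
Reagents that add atoms: none
Why: Ley–Griffith oxidation of a lactol to the lactone; silyl ether and trisubstituted alkenes are not affected.

Step 16
Reactants: 29 tricyclic lactone
Product: 31 11-bromo lactone (bromine on the convex face at C11), via lithium enolate 30 (not isolated)
Conditions: LiN(SiMe3)2, THF, −78 °C, 10 min; NBS, −78 °C; aq. NH4Cl
Reagents that add atoms: N-bromosuccinimide, O=C1CCC(=O)N1Br
Why: Enolate bromination at the only acidic position; the cis ring fusion forces the halogen onto the convex face.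

Step 17
Reactants: 31 11-bromo lactone
Product: 33 6-hydroxy-15-[(tert-butyldimethylsilyl)oxy]germacra-1(10)E,4(ring-cis),11(13)-trien-12,8-olide (6R,7S,8S), via bromozinc enolate 32 (not isolated)
Conditions: Zn dust (activated with Me3SiCl), THF, 45 °C; aq. NH4Cl
Reagents that add atoms: none
Why: Zinc insertion gives a Reformatsky enolate that expels the β-oxygen (Boord-type reductive elimination), which cleaves C13–O6 and should reveal the exocyclic methylene and the free 6-hydroxyl in one step; the ring fusion holds O6 out of the enolate plane, and the reverse 5-endo addition is slow.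

Step 18
Reactants: 34 [(tert-butyldimethylsilyl)oxy]acetaldehyde; 35 ethyl 2-(triphenylphosphoranylidene)propanoate
Product: 36 ethyl (2E)-4-[(tert-butyldimethylsilyl)oxy]-2-methylbut-2-enoate
Conditions: toluene, 80 °C
Reagents that add atoms: none
Why: Wittig reaction of a stabilised, α-branched ylide, which should give the E-trisubstituted enoate.

Step 19
Reactants: 36 ethyl ester
Product: 37 (2E)-4-[(tert-butyldimethylsilyl)oxy]-2-methylbut-2-enoic acid
Conditions: LiOH, THF/MeOH/H2O, 23 °C; aq. HCl to pH 4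
Reagents that add atoms: lithium hydroxide, [Li+].[OH-]
Why: Saponification; the primary silyl ether tolerates dilute hydroxide and the brief mild acidification.

Step 20
Reactants: 33 hydroxy lactone; 37 silyloxy acid
Product: 39 6-O-[(2E)-4-(tert-butyldimethylsilyloxy)-2-methylbut-2-enoyl] ester of 33, via mixed anhydride 38 (not isolated)
Conditions: 2,4,6-trichlorobenzoyl chloride, Et3N, THF, 23 °C; then 33, 4-(dimethylamino)pyridine, toluene, 23 °C
Reagents that add atoms: none
Why: Yamaguchi esterification acylates the hindered secondary allylic alcohol on oxygen, so C6 keeps its configuration and the enoate geometry is retained.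

Step 21
Reactants: 39 bis-silyl ether
Product: 40 target, 6-O-[(2E)-4-hydroxy-2-methylbut-2-enoyl]-15-hydroxygermacra-1(10)E,4(ring-cis),11(13)-trien-12,8-olide (6R,7R,8S)
Conditions: HF·pyridine, pyridine, THF, 0 → 23 °C
Reagents that add atoms: none
Why: Buffered fluoride removes both primary silyl ethers without base, so the α-methylene lactone and the allylic ester should survive.

**Compound list**

1 | pent-1-en-4-yne | C=CCC#C | starting material
2 | oxirane | C1CO1 | starting material
3 | dimethyl[(1E)-2-methylpenta-1,4-dien-1-yl]alane | C=CC/C(C)=C/[Al](C)C | intermediate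
4 | lithium butyl(dimethyl)[(1E)-2-methylpenta-1,4-dien-1-yl]aluminate | [Li+].CCCC[Al-](C)(C)/C=C(C)/CC=C | intermediate
5 | (3E)-4-methylhepta-3,6-dien-1-ol | C=CC/C(C)=C/CCO | intermediate
6 | (4E)-7-bromo-4-methylhepta-1,4-diene | C=CC/C(C)=C/CCBr | intermediate
7 | (2S)-but-3-ene-1,2-diol | OC[C@@H](O)C=C | starting material
8 | (2S)-1-[(tert-butyldiphenylsilyl)oxy]but-3-en-2-ol | CC(C)(C)[Si](OC[C@@H](O)C=C)(c1ccccc1)c1ccccc1 | intermediate
9 | (2S,3E,6E)-9-bromo-1-[(tert-butyldiphenylsilyl)oxy]-6-methylnona-3,6-dien-2-ol | CC(C)(C)[Si](OC[C@@H](O)/C=C/C/C(C)=C/CCBr)(c1ccccc1)c1ccccc1 | intermediate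
10 | di-tert-butyl malonate | CC(C)(C)OC(=O)CC(=O)OC(C)(C)C | starting material
11 | paraformaldehyde (formaldehyde unit) | C=O | starting material
12 | di-tert-butyl 2-methylidenepropanedioate | C=C(C(=O)OC(C)(C)C)C(=O)OC(C)(C)C | intermediate
13 | sodium (2S,3E,6E)-9-bromo-1-[(tert-butyldiphenylsilyl)oxy]-6-methylnona-3,6-dien-2-olate | [Na+].[O-][C@H](CO[Si](c1ccccc1)(c1ccccc1)C(C)(C)C)/C=C/C/C(C)=C/CCBr | intermediate
14 | di-tert-butyl 2-[({(2S,3E,6E)-9-bromo-1-[(tert-butyldiphenylsilyl)oxy]-6-methylnona-3,6-dien-2-yl}oxy)methyl]propanedioate | CC(C)(C)OC(=O)C(CO[C@H](CO[Si](c1ccccc1)(c1ccccc1)C(C)(C)C)/C=C/C/C(C)=C/CCBr)C(=O)OC(C)(C)C | intermediate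
15 | C11-centred malonyl radical of 14 | CC(C)(C)OC(=O)[C](CO[C@H](CO[Si](c1ccccc1)(c1ccccc1)C(C)(C)C)/C=C/C/C(C)=C/CCBr)C(=O)OC(C)(C)C | intermediate
16 | di-tert-butyl 4,5-trans-5-{[(tert-butyldiphenylsilyl)oxy]methyl}oxolane-3,3-dicarboxylate carrying at C4 the (3E)-6-bromo-3-methylhex-3-en-1-yl chain with the radical at its C1 (= C8) | CC(C)(C)OC(=O)C1(C(=O)OC(C)(C)C)CO[C@H](CO[Si](c2ccccc2)(c2ccccc2)C(C)(C)C)[C@H]1[CH]C/C(C)=C/CCBr | intermediate
17 | tert-butyl 3-[(2E)-5-bromo-2-methylpent-2-en-1-yl]-4-{[(tert-butyldiphenylsilyl)oxy]methyl}-1-oxotetrahydro-1H,3H-furo[3,4-c]furan-6a-carboxylate (cis-fused; 3,3a-trans; 3a,4-trans; C6, C7, C8 as in 40) | O=C1O[C@@H](C/C(C)=C/CCBr)[C@H]2[C@]1(C(=O)OC(C)(C)C)CO[C@@H]2CO[Si](c1ccccc1)(c1ccccc1)C(C)(C)C | intermediate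
18 | trimethylsilyl ester corresponding to 17 | O=C1O[C@@H](C/C(C)=C/CCBr)[C@H]2[C@]1(C(=O)O[Si](C)(C)C)CO[C@@H]2CO[Si](c1ccccc1)(c1ccccc1)C(C)(C)C | intermediate
19 | 6a-carboxylic acid corresponding to 17 | O=C1O[C@@H](C/C(C)=C/CCBr)[C@H]2[C@]1(C(=O)O)CO[C@@H]2CO[Si](c1ccccc1)(c1ccccc1)C(C)(C)C | intermediate
20 | 3-[(2E)-5-bromo-2-methylpent-2-en-1-yl]-4-{[(tert-butyldiphenylsilyl)oxy]methyl}tetrahydro-1H,3H-furo[3,4-c]furan-1-one (cis-fused; 3,3a-trans; 3a,4-trans) | O=C1O[C@@H](C/C(C)=C/CCBr)[C@H]2[C@@H]1CO[C@@H]2CO[Si](c1ccccc1)(c1ccccc1)C(C)(C)C | intermediate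
21 | triethyl phosphonoacetate | CCOC(=O)CP(=O)(OCC)OCC | starting material
22 | sodium salt of triethyl phosphonoacetate | [Na+].CCOC(=O)[CH-]P(=O)(OCC)OCC | intermediate
23 | ethyl (5E)-7-[4-{[(tert-butyldiphenylsilyl)oxy]methyl}-1-oxotetrahydro-1H,3H-furo[3,4-c]furan-3-yl]-2-(diethoxyphosphoryl)-6-methylhept-5-enoate (core as in 20; C-2 epimers) | O=C1O[C@@H](C/C(C)=C/CCC(C(=O)OCC)P(=O)(OCC)OCC)[C@H]2[C@@H]1CO[C@@H]2CO[Si](c1ccccc1)(c1ccccc1)C(C)(C)C | intermediate
24 | ethyl (5E)-2-(diethoxyphosphoryl)-7-[4-(hydroxymethyl)-1-oxotetrahydro-1H,3H-furo[3,4-c]furan-3-yl]-6-methylhept-5-enoate | O=C1O[C@@H](C/C(C)=C/CCC(C(=O)OCC)P(=O)(OCC)OCC)[C@H]2[C@@H]1CO[C@@H]2CO | intermediate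
25 | ethyl (5E)-2-(diethoxyphosphoryl)-7-(4-formyl-1-oxotetrahydro-1H,3H-furo[3,4-c]furan-3-yl)-6-methylhept-5-enoate | O=C1O[C@@H](C/C(C)=C/CCC(C(=O)OCC)P(=O)(OCC)OCC)[C@H]2[C@@H]1CO[C@@H]2C=O | intermediate
26 | ethyl 13,6-epoxygermacra-1(10)E,4(ring-cis)-dien-12,8-olid-15-oate (tricycle; C6, C7, C8 as in 40; H-11 cis to H-7) | O=C1O[C@H]2C/C(C)=C/CC/C(C(=O)OCC)=C\[C@H]3OC[C@H]1[C@H]23 | intermediate
27 | lactol diol from 26 (C15 = CH2OH; C12 = CHOH, both epimers) | OC1O[C@H]2C/C(C)=C/CC/C(CO)=C\[C@H]3OC[C@H]1[C@H]23 | intermediate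
28 | 15-O-tert-butyldimethylsilyl ether of lactol 27 | OC1O[C@H]2C/C(C)=C/CC/C(CO[Si](C)(C)C(C)(C)C)=C\[C@H]3OC[C@H]1[C@H]23 | intermediate
29 | 15-[(tert-butyldimethylsilyl)oxy]-13,6-epoxygermacra-1(10)E,4(ring-cis)-dien-12,8-olide | O=C1O[C@H]2C/C(C)=C/CC/C(CO[Si](C)(C)C(C)(C)C)=C\[C@H]3OC[C@H]1[C@H]23 | intermediate
30 | lithium enolate of 29 (C11=C12) | [Li+].[O-]C1=C2CO[C@@H]3/C=C(CO[Si](C)(C)C(C)(C)C)\CC/C=C(C)/C[C@H](O1)[C@@H]23 | intermediate
31 | 11-bromo derivative of 29 (bromine cis to H-7) | O=C1O[C@H]2C/C(C)=C/CC/C(CO[Si](C)(C)C(C)(C)C)=C\[C@H]3OC[C@@]1(Br)[C@H]23 | intermediate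
32 | bromozinc enolate from 31 | Br[Zn]OC1=C2CO[C@@H]3/C=C(CO[Si](C)(C)C(C)(C)C)\CC/C=C(C)/C[C@H](O1)[C@@H]23 | intermediate
33 | (6R,7S,8S)-15-[(tert-butyldimethylsilyl)oxy]-6-hydroxygermacra-1(10)E,4(ring-cis),11(13)-trien-12,8-olide | C=C1C(=O)O[C@H]2C/C(C)=C/CC/C(CO[Si](C)(C)C(C)(C)C)=C\[C@@H](O)[C@H]12 | intermediate
34 | [(tert-butyldimethylsilyl)oxy]acetaldehyde | CC(C)(C)[Si](C)(C)OCC=O | starting material
35 | ethyl 2-(triphenylphosphoranylidene)propanoate | CCOC(=O)C(C)=P(c1ccccc1)(c1ccccc1)c1ccccc1 | starting material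
36 | ethyl (2E)-4-[(tert-butyldimethylsilyl)oxy]-2-methylbut-2-enoate | CCOC(=O)/C(C)=C/CO[Si](C)(C)C(C)(C)C | intermediate
37 | (2E)-4-[(tert-butyldimethylsilyl)oxy]-2-methylbut-2-enoic acid | OC(=O)/C(C)=C/CO[Si](C)(C)C(C)(C)C | intermediate
38 | mixed anhydride of 37 with 2,4,6-trichlorobenzoic acid | O=C(OC(=O)/C(C)=C/CO[Si](C)(C)C(C)(C)C)c1c(Cl)cc(Cl)cc1Cl | intermediate
39 | 6-O-[(2E)-4-(tert-butyldimethylsilyloxy)-2-methylbut-2-enoyl] ester of 33 | C=C1C(=O)O[C@H]2C/C(C)=C/CC/C(CO[Si](C)(C)C(C)(C)C)=C\[C@@H](OC(=O)/C(C)=C/CO[Si](C)(C)C(C)(C)C)[C@H]12 | intermediate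
40 | target: (6R,7R,8S)-15-hydroxy-6-[(2E)-4-hydroxy-2-methylbut-2-enoyloxy]germacra-1(10)E,4(ring-cis),11(13)-trien-12,8-olide | C=C1C(=O)O[C@H]2C/C(C)=C/CC/C(CO)=C\[C@@H](OC(=O)/C(C)=C/CO)[C@H]12 | target

**Step count**

Total steps: 21. Longest linear sequence: 17 (steps 1, 2, 4, 6–17, 20, 21).

**Steps most likely to fail**

1. Step 12 (ring closure). Intermolecular olefination to dimers and oligomers may outrun closure of the strained ten-membered ring, and the base may epimerise the α-alkoxy aldehyde. The fallback closes the same bond by metathesis and sets out from 23. Aqueous formaldehyde and K2CO3 should convert the phosphonate into the acrylate ethyl 2-methylidene-hept-5-enoate analogue of 23 F2. Bu4NF/AcOH should give the 4-hydroxymethyl acrylate F3, and Dess–Martin oxidation the 4-formyl acrylate F4. Methylenation with Zn, CH2I2 and TiCl4 should give the 4-vinyl acrylate F5. Ring-closing metathesis between the vinyl group and the acrylate (second-generation Hoveyda–Grubbs catalyst, toluene, 80 °C, 1 mM) would come back to the route at 26. This fallback has its own weakness: the vinyl group can also close a six-membered ring onto the C1=C10 alkene.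

2. Step 7 (key step). Copper-mediated β-hydride loss from C8 to a C8=C9 diene may compete with lactonisation, or the 5-exo closure may show poor facial selectivity at C7. The fallback is ionic and sets out from 14. Iodocarbocyclisation of the titanium malonate enolate (Ti(Ot-Bu)4, I2, CuO, CH2Cl2, 23 °C) should add C11 and iodine anti across the E-alkene in a 5-exo mode. This gives di-tert-butyl 4,5-trans-4-[(3E)-6-bromo-1-iodo-3-methylhex-3-en-1-yl]-5-{[(tert-butyldiphenylsilyl)oxy]methyl}oxolane-3,3-dicarboxylate F1. Warming in toluene at 80 °C lets the cis ester displace iodide with inversion and lose 2-methylpropene, a net syn carbo-oxygenation that comes back to the route at 17. This variant depends on the E-alkene from step 4 being pure.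

3. Step 17 (opening of the oxolane). The zinc enolate may be protonated, giving simple debromination back to 29, faster than it expels the ring oxygen, because the C13–O6 bond is only partly aligned with the enolate. The fallback is a base-induced retro-oxa-Michael opening and sets out from 29. Lithium enolate 30 is made as in step 16 and warmed to 0 °C without an electrophile, so that E1cB cleavage of C13–O6 gives the lithium alkoxide of 33 F6. A cold quench with AcOH comes back to the route at 33.

Further compounds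
F1 | step 7 | di-tert-butyl 4,5-trans-4-[(3E)-6-bromo-1-iodo-3-methylhex-3-en-1-yl]-5-{[(tert-butyldiphenylsilyl)oxy]methyl}oxolane-3,3-dicarboxylate | CC(C)(C)OC(=O)C1(C(=O)OC(C)(C)C)CO[C@H](CO[Si](c2ccccc2)(c2ccccc2)C(C)(C)C)[C@H]1[C@H](I)C/C(C)=C/CCBr
F2 | step 12 | ethyl (5E)-7-[4-{[(tert-butyldiphenylsilyl)oxy]methyl}-1-oxotetrahydro-1H,3H-furo[3,4-c]furan-3-yl]-6-methyl-2-methylidenehept-5-enoate | O=C1O[C@@H](C/C(C)=C/CCC(=C)C(=O)OCC)[C@H]2[C@@H]1CO[C@@H]2CO[Si](c1ccccc1)(c1ccccc1)C(C)(C)C
F3 | step 12 | ethyl (5E)-7-[4-(hydroxymethyl)-1-oxotetrahydro-1H,3H-furo[3,4-c]furan-3-yl]-6-methyl-2-methylidenehept-5-enoate | O=C1O[C@@H](C/C(C)=C/CCC(=C)C(=O)OCC)[C@H]2[C@@H]1CO[C@@H]2CO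
F4 | step 12 | ethyl (5E)-7-(4-formyl-1-oxotetrahydro-1H,3H-furo[3,4-c]furan-3-yl)-6-methyl-2-methylidenehept-5-enoate | O=C1O[C@@H](C/C(C)=C/CCC(=C)C(=O)OCC)[C@H]2[C@@H]1CO[C@@H]2C=O
F5 | step 12 | ethyl (5E)-7-(4-ethenyl-1-oxotetrahydro-1H,3H-furo[3,4-c]furan-3-yl)-6-methyl-2-methylidenehept-5-enoate | O=C1O[C@@H](C/C(C)=C/CCC(=C)C(=O)OCC)[C@H]2[C@@H]1CO[C@@H]2C=C
F6 | step 17 | lithium alkoxide of 33 | C=C1C(=O)O[C@H]2C/C(C)=C/CC/C(CO[Si](C)(C)C(C)(C)C)=C\[C@@H]([O-])[C@H]12.[Li+]
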